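**Retrosynthetic overview**

1. The ester C–O bond is made last. The C4 carbinol comes from a hydroxyl-directed reduction of a C4 ketone, and the tertiary C3–OH from a C3–B bond oxidized with retention.
2. The cyclopentane is closed in one operation: C1–C2 and C3–C3a are formed by an SmI2-catalysed radical-relay (3+2) cycloaddition of a cyclopropane-fused cycloheptenone with CH2=C(iPr)Bpin. The ring fusion is then equilibrated to trans at C3a.
3. Enabling feature: in the seven-membered ring C3a is α and C8a is β to the C4 carbonyl, and C1 sits on C8a. C1–C8a–C3a can therefore be stored as a cyclopropane fused to the ring (a bicyclo[5.1.0]octenone). One-electron reduction of C4=O opens its external C1–C3a bond to a C1 radical and a C3a enolate carbon.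
4. Absolute configuration (C8a): achiral 3,6-dimethylcyclohepta-2,6-dienone, addition of an (S)-sulfoximine, hydroxyl-directed cyclopropanation, separation of diastereomers, thermal release of the ketone.
5. Ring order: seven-membered ring first, by (4+3) cycloaddition of 2,5-dimethylfuran with an oxyallyl cation, hydrogenation and acid ring-opening; then the temporary cyclopropane; the cyclopentane last.

Key step: step 9

Remark on the chemistry: locants C1–C8a are those of the octahydroazulene skeleton of the target; (S)-N,S-dimethyl-S-phenylsulfoximine and 1,1,3,3-tetrabromoacetone are taken as commercial.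

**Route**

Step 1
Reactants: 1 2,5-dimethylfuran; 2 1,1,3,3-tetrabromoacetone
Product: 4 (1R,5S)-1,5-dimethyl-8-oxabicyclo[3.2.1]oct-6-en-3-one, via dibromo cycloadduct 3 (not isolated)
Conditions: Zn–Ag couple, THF, −10 °C → rt; then Zn–Cu couple, NH4Cl, MeOH, rt
Reagents that add atoms: none
Why: Reductive debromination of 2 generates a 2-oxyallyl cation that undergoes (4+3) cycloaddition across the 2,5-positions of the electron-rich furan, and zinc then removes the two α-bromines; the bicycle is meso, so no stereochemical issue arises.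

Step 2
Reactants: 4 (1R,5S)-1,5-dimethyl-8-oxabicyclo[3.2.1]oct-6-en-3-one
Product: 5 (1R,5S)-1,5-dimethyl-8-oxabicyclo[3.2.1]octan-3-one
Conditions: H2 (1 atm), 10% Pd/C, EtOAc, rt
Reagents that add atoms: none
Why: Heterogeneous catalytic hydrogenation of the strained, unhindered bridge alkene, with ketone and bridging ether inert.

Step 3
Reactants: 5 (1R,5S)-1,5-dimethyl-8-oxabicyclo[3.2.1]octan-3-one
Product: 7 3,6-dimethylcyclohepta-2,6-dien-1-one, via hydroxy enone 6 (not isolated)
Conditions: FSO3H, CH2Cl2, −78 → 0 °C; aq. NaHCO3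
Reagents that add atoms: none
Why: Acid-induced β-elimination of the bridging ether oxygen (a tertiary C–O bond β to the ketone) and dehydration of the resulting tertiary β-hydroxy ketone should give the cross-conjugated dienone, the known strong-acid opening of hydrogenated furan–oxyallyl cycloadducts.

Step 4
Reactants: 7 3,6-dimethylcyclohepta-2,6-dien-1-one; 8 (S)-N,S-dimethyl-S-phenylsulfoximine
Product: 10 3,6-dimethyl-1-{[(S)-N-methyl-S-phenylsulfonimidoyl]methyl}cyclohepta-2,6-dien-1-ol, via lithiated sulfoximine 9 (not isolated)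
Conditions: 8, n-BuLi, THF, −78 °C; then 7, −78 °C; H2O
Reagents that add atoms: none
Why: 1,2-Addition of the α-lithiated sulfoximine to the ketone; because the two ring arms are identical the carbinol carbon is not stereogenic and a single adduct should form.

Step 5
Reactants: 10 3,6-dimethyl-1-{[(S)-N-methyl-S-phenylsulfonimidoyl]methyl}cyclohepta-2,6-dien-1-ol
Product: 11 (1R,2S,7S)-4,7-dimethyl-2-{[(S)-N-methyl-S-phenylsulfonimidoyl]methyl}bicyclo[5.1.0]oct-3-en-2-ol
Conditions: Et2Zn (1.1 equiv), CH2I2 (1.1 equiv), CH2Cl2, −10 → 0 °C; chromatographic separation of the diastereomers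
Reagents that add atoms: diiodomethane, ICI
Why: Hydroxyl-directed Simmons–Smith cyclopropanation (Furukawa variant) delivers CH2 syn to the zinc alkoxide and so fixes C1 and C7 relative to C2; the sulfur stereocentre makes the two ring alkenes diastereotopic, so the two syn mono-adducts are diastereomers and the (1R,2S,7S) isomer is separated and carried on.

Step 6
Reactants: 11 (1R,2S,7S)-4,7-dimethyl-2-{[(S)-N-methyl-S-phenylsulfonimidoyl]methyl}bicyclo[5.1.0]oct-3-en-2-ol
Product: 12 (1R,7S)-4,7-dimethylbicyclo[5.1.0]oct-3-en-2-one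
Conditions: toluene, 110 °C
Reagents that add atoms: none
Why: Thermal retro-addition of the β-hydroxysulfoximine (the sulfoximine method for optically active cyclopropyl ketones) should release the enone without touching the cyclopropane stereocentres.

Step 7
Reactants: 13 3-methylbutan-2-one
Product: 15 3-methylbut-1-en-2-yl trifluoromethanesulfonate, via lithium enolate 14 (not isolated)
Conditions: LDA, THF, −78 °C; then PhNTf2, −78 → 0 °C
Reagents that add atoms: N-phenylbis(trifluoromethanesulfonimide), O=S(=O)(N(c1ccccc1)S(=O)(=O)C(F)(F)F)C(F)(F)F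
Why: Kinetic deprotonation at the methyl group and O-sulfonylation of the less substituted enolate (enol triflate formation).

Step 8
Reactants: 15 3-methylbut-1-en-2-yl trifluoromethanesulfonate
Product: 16 4,4,5,5-tetramethyl-2-(3-methylbut-1-en-2-yl)-1,3,2-dioxaborolane
Conditions: B2pin2, PdCl2(PPh3)2 (3 mol%), PPh3, KOPh, toluene, 50 °C
Reagents that add atoms: bis(pinacolato)diboron, CC1(C)OB(OC1(C)C)B1OC(C)(C)C(C)(C)O1
Why: Miyaura borylation of an alkenyl triflate (oxidative addition, phenoxide-assisted transmetalation, reductive elimination).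

Step 9
Reactants: 12 (1R,7S)-4,7-dimethylbicyclo[5.1.0]oct-3-en-2-one; 16 4,4,5,5-tetramethyl-2-(3-methylbut-1-en-2-yl)-1,3,2-dioxaborolane
Product: 17 (3S,3aR,8aR)-6,8a-dimethyl-3-(propan-2-yl)-3-(4,4,5,5-tetramethyl-1,3,2-dioxaborolan-2-yl)-2,3,3a,7,8,8a-hexahydroazulen-4(1H)-one (cis-fused)
Conditions: SmI2 (20 mol%), Sm powder (20 mol%), 16 (3 equiv), THF (0.1 M), 55 °C, Ar
Reagents that add atoms: none
Why: Proposed new method: Sm(II) reduces the enone carbonyl of 12, the ketyl opens the external C1–C8 cyclopropane bond (bicyclooctenone numbering) to a samarium(III) dienolate carrying a primary CH2 radical, this radical adds to the CH2 terminus of the electron-poor alkenyl boronate 16 (new C1–C2 bond, azulene numbering), the tertiary α-boryl radical closes onto the enolate α-carbon (new C3–C3a bond), and back electron transfer from the product ketyl to Sm(III) returns Sm(II), so the whole is a radical-relay formal (3+2) cycloaddition. The closest known reaction type is the SmI2-catalysed coupling of alkyl and bicyclic cyclopropyl ketones with alkynes and alkenes, together with the related insertion of electron-poor alkenes into bicyclo[1.1.0]butyl ketones; not shown so far are a cross-conjugated cyclopropyl enone as the three-carbon partner and a 1,1-disubstituted alkenyl boronate as an enol surrogate. The cyclopentane closes by 5-exo-trig radical cyclization onto a ring sp2 carbon, which can only be reached from the face that carries the CH2 tether, so the hydroazulenone should form cis-fused and C3a is set by this geometric constraint (it is inverted in step 10), while C8a is carried over unchanged from 12. At C3 a chair-like transition state with the larger isopropyl group pseudo-equatorial should place isopropyl syn to C4 and the flat boryl group on the face of the angular methyl group, the arrangement that oxidation with retention turns into the required carbinol. The step needs cleavage of the external and not the ring-fusion cyclopropane bond, and capture of the radical by 16 before it is reduced or abstracts hydrogen from THF: better overlap of the external bond with the ketyl π system in the cis-fused bicyclo[5.1.0] frame, reversible opening with faster trapping of the unhindered primary radical, polarity matching in both C–C bond formations and the excess of 16 should secure this.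

Step 10
Reactants: 17 (3S,3aR,8aR)-6,8a-dimethyl-3-(propan-2-yl)-3-(4,4,5,5-tetramethyl-1,3,2-dioxaborolan-2-yl)-2,3,3a,7,8,8a-hexahydroazulen-4(1H)-one
Product: 18 (3S,3aS,8aR)-6,8a-dimethyl-3-(propan-2-yl)-3-(4,4,5,5-tetramethyl-1,3,2-dioxaborolan-2-yl)-2,3,3a,7,8,8a-hexahydroazulen-4(1H)-one (trans-fused)
Conditions: DBU (0.5 equiv), toluene, 50 °C
Reagents that add atoms: none
Why: Base-mediated α-epimerization: reversible deprotonation at C3a equilibrates the ring fusion, and the trans isomer is expected to be favoured because it removes the syn relationship between isopropyl and C4 and allows a carbonyl O→B contact, while C3 and C8a cannot change.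

Step 11
Reactants: 18 (3S,3aS,8aR)-6,8a-dimethyl-3-(propan-2-yl)-3-(4,4,5,5-tetramethyl-1,3,2-dioxaborolan-2-yl)-2,3,3a,7,8,8a-hexahydroazulen-4(1H)-one
Product: 19 (3R,3aR,8aS)-3-hydroxy-6,8a-dimethyl-3-(propan-2-yl)-2,3,3a,7,8,8a-hexahydroazulen-4(1H)-one
Conditions: NaBO3·4H2O (5 equiv), THF/H2O 1:1, rt
Reagents that add atoms: sodium perborate (written as monomeric NaBO3), O=BO[O-].[Na+]
Why: Oxidation of the tertiary pinacol boronate (1,2-shift of carbon from boron to oxygen) proceeds with retention at C3, and the mild perborate medium should spare the β-hydroxy ketone and the enone.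

Step 12
Reactants: 19 (3R,3aR,8aS)-3-hydroxy-6,8a-dimethyl-3-(propan-2-yl)-2,3,3a,7,8,8a-hexahydroazulen-4(1H)-one
Product: 20 (3R,3aS,4S,8aS)-6,8a-dimethyl-3-(propan-2-yl)-1,2,3,3a,4,7,8,8a-octahydroazulene-3,4-diol
Conditions: Me4NBH(OAc)3 (5 equiv), MeCN/AcOH 1:1, −25 °C
Reagents that add atoms: none
Why: Evans–Saksena hydroxyl-directed reduction: the C3 oxygen binds boron and delivers hydride intramolecularly to the face of the C4 carbonyl on which it lies (the face of the angular methyl), so the new C4–OH should stand cis to H3a (anti 1,3-diol) with 1,2-selectivity on the enone.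

Step 13
Reactants: 20 (3R,3aS,4S,8aS)-6,8a-dimethyl-3-(propan-2-yl)-1,2,3,3a,4,7,8,8a-octahydroazulene-3,4-diol; 21 4-methoxybenzoyl chloride
Product: 22 (3R,3aS,4S,8aS)-3-hydroxy-6,8a-dimethyl-3-(propan-2-yl)-1,2,3,3a,4,7,8,8a-octahydroazulen-4-yl 4-methoxybenzoate
Conditions: pyridine, DMAP (cat.), CH2Cl2, 0 °C → rt
Reagents that add atoms: none
Why: DMAP-catalysed acylation of the secondary allylic alcohol, the hindered tertiary C3–OH staying free.

**Compound list**

1 | 2,5-dimethylfuran | Cc1ccc(C)o1 | starting material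
2 | 1,1,3,3-tetrabromoacetone | O=C(C(Br)Br)C(Br)Br | starting material
3 | 2,4-dibromo-1,5-dimethyl-8-oxabicyclo[3.2.1]oct-6-en-3-one (mixture of C2/C4 isomers) | C[C@@]12C(Br)C(=O)C(Br)[C@@](C)(O1)C=C2 | intermediate
4 | (1R,5S)-1,5-dimethyl-8-oxabicyclo[3.2.1]oct-6-en-3-one (meso) | C[C@@]12CC(=O)C[C@@](C)(O1)C=C2 | intermediate
5 | (1R,5S)-1,5-dimethyl-8-oxabicyclo[3.2.1]octan-3-one (meso) | C[C@@]12CC(=O)C[C@@](C)(O1)CC2 | intermediate
6 | 6-hydroxy-3,6-dimethylcyclohept-2-en-1-one (racemic) | CC1=CC(=O)CC(C)(O)CC1 | intermediate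
7 | 3,6-dimethylcyclohepta-2,6-dien-1-one | CC1=CC(=O)C=C(C)CC1 | intermediate
8 | (S)-N,S-dimethyl-S-phenylsulfoximine | CN=[S@@](=O)(c1ccccc1)C | starting material
9 | {[(S)-N-methyl-S-phenylsulfonimidoyl]methyl}lithium | CN=[S@@](=O)(c1ccccc1)[CH2-].[Li+] | intermediate
10 | 3,6-dimethyl-1-{[(S)-N-methyl-S-phenylsulfonimidoyl]methyl}cyclohepta-2,6-dien-1-ol | CN=[S@@](=O)(c1ccccc1)CC1(O)C=C(C)CCC(C)=C1 | intermediate
11 | (1R,2S,7S)-4,7-dimethyl-2-{[(S)-N-methyl-S-phenylsulfonimidoyl]methyl}bicyclo[5.1.0]oct-3-en-2-ol | CN=[S@@](=O)(c1ccccc1)C[C@]1(O)C=C(C)CC[C@@]2(C)C[C@@H]12 | intermediate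
12 | (1R,7S)-4,7-dimethylbicyclo[5.1.0]oct-3-en-2-one | O=C1C=C(C)CC[C@@]2(C)C[C@@H]12 | intermediate
13 | 3-methylbutan-2-one | CC(C)C(C)=O | starting material
14 | lithium 3-methylbut-1-en-2-olate | [Li+].[O-]C(=C)C(C)C | intermediate
15 | 3-methylbut-1-en-2-yl trifluoromethanesulfonate | C=C(OS(=O)(=O)C(F)(F)F)C(C)C | intermediate
16 | 4,4,5,5-tetramethyl-2-(3-methylbut-1-en-2-yl)-1,3,2-dioxaborolane | C=C(B1OC(C)(C)C(C)(C)O1)C(C)C | intermediate
17 | (3S,3aR,8aR)-6,8a-dimethyl-3-(propan-2-yl)-3-(4,4,5,5-tetramethyl-1,3,2-dioxaborolan-2-yl)-2,3,3a,7,8,8a-hexahydroazulen-4(1H)-one | O=C1C=C(C)CC[C@@]2(C)CC[C@@](B3OC(C)(C)C(C)(C)O3)(C(C)C)[C@@H]12 | intermediate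
18 | (3S,3aS,8aR)-6,8a-dimethyl-3-(propan-2-yl)-3-(4,4,5,5-tetramethyl-1,3,2-dioxaborolan-2-yl)-2,3,3a,7,8,8a-hexahydroazulen-4(1H)-one | O=C1C=C(C)CC[C@@]2(C)CC[C@@](B3OC(C)(C)C(C)(C)O3)(C(C)C)[C@H]12 | intermediate
19 | (3R,3aR,8aS)-3-hydroxy-6,8a-dimethyl-3-(propan-2-yl)-2,3,3a,7,8,8a-hexahydroazulen-4(1H)-one | O=C1C=C(C)CC[C@@]2(C)CC[C@@](O)(C(C)C)[C@H]12 | intermediate
20 | (3R,3aS,4S,8aS)-6,8a-dimethyl-3-(propan-2-yl)-1,2,3,3a,4,7,8,8a-octahydroazulene-3,4-diol | O[C@H]1C=C(C)CC[C@@]2(C)CC[C@@](O)(C(C)C)[C@H]12 | intermediate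
21 | 4-methoxybenzoyl chloride | COc1ccc(C(=O)Cl)cc1 | starting material
22 | (3R,3aS,4S,8aS)-3-hydroxy-6,8a-dimethyl-3-(propan-2-yl)-1,2,3,3a,4,7,8,8a-octahydroazulen-4-yl 4-methoxybenzoate | COc1ccc(C(=O)O[C@H]2C=C(C)CC[C@@]3(C)CC[C@@](O)(C(C)C)[C@H]23)cc1 | target

**Step count**

Total: 13 steps. Longest linear sequence: 11 steps (steps 1–6 and 9–13); steps 7–8 make the boronate partner.

**Steps most likely to fail**

1. Step 9 (Proposed new method). What may go wrong: opening of the ring-fusion cyclopropane bond (ring expansion to an eight-membered ring), reduction or hydrogen abstraction of the primary radical before it adds to 16, and loss of the samarium catalyst through irreversible enone reduction. Fallback with known chemistry, from 7 to 19: the cyclopentane is built by conjugate addition and aldol addition instead. 2-(2-Bromoethyl)-2-(propan-2-yl)-1,3-dioxolane F1 (from 4-methylpent-1-en-3-one, HBr and ethylene glycol) is converted with magnesium into {2-[2-(propan-2-yl)-1,3-dioxolan-2-yl]ethyl}magnesium bromide F2. Copper-catalysed asymmetric conjugate addition of F2 to dienone 7 with a chiral N-heterocyclic carbene or phosphoramidite ligand should desymmetrize 7 and create the quaternary centre, giving (S)-3,6-dimethyl-6-{2-[2-(propan-2-yl)-1,3-dioxolan-2-yl]ethyl}cyclohept-2-en-1-one F3. Aqueous HCl in THF should release (S)-3,6-dimethyl-6-(4-methyl-3-oxopentyl)cyclohept-2-en-1-one F4. Base under equilibrating conditions (K2CO3, MeOH) should then close the five-membered ring by intramolecular aldol addition, and the route is rejoined at 19.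

2. Step 10. What may go wrong: the equilibration at C3a stalls or does not favour the trans series, for instance because the ring closure of step 9 placed boron and isopropyl on C3 the other way round; protodeboronation under base is a further risk. Fallback, from 17 to 19: the boronate 17 is oxidized directly with sodium perborate to cis-fused (3R,3aS,8aS)-3-hydroxy-6,8a-dimethyl-3-(propan-2-yl)-2,3,3a,7,8,8a-hexahydroazulen-4(1H)-one F5. F5 is then held under aldol-equilibrating base (Ba(OH)2 or K2CO3 in MeOH), where enolization at C3a and retro-aldol opening to (S)-3,6-dimethyl-6-(4-methyl-3-oxopentyl)cyclohept-2-en-1-one F6 with re-closure allow C3 and C3a to settle under thermodynamic control. The hydrogen-bonded trans-fused aldol 19 is the expected sink, where the route is rejoined.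

3. Step 5. What may go wrong: poor discrimination between the two diastereotopic ring alkenes, over-cyclopropanation, and ionization of the doubly allylic tertiary alcohol by zinc Lewis acids. Fallback, from 7 to 12: the chirality is brought in by a reagent instead of an auxiliary. Luche reduction (NaBH4, CeCl3, MeOH) of 7 should give achiral 3,6-dimethylcyclohepta-2,6-dien-1-ol F7. Enantiotopic-group-selective Simmons–Smith cyclopropanation with Zn(CH2I)2 and a chiral tartramide-derived butyldioxaborolane ligand should give (1R,2S,7S)-4,7-dimethylbicyclo[5.1.0]oct-3-en-2-ol F8. Oxidation with MnO2 returns to the route at 12.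

**Further compounds**

F1 | step 9 | 2-(2-bromoethyl)-2-(propan-2-yl)-1,3-dioxolane | BrCCC1(C(C)C)OCCO1
F2 | step 9 | {2-[2-(propan-2-yl)-1,3-dioxolan-2-yl]ethyl}magnesium bromide | Br[Mg]CCC1(C(C)C)OCCO1
F3 | step 9 | (S)-3,6-dimethyl-6-{2-[2-(propan-2-yl)-1,3-dioxolan-2-yl]ethyl}cyclohept-2-en-1-one | CC1=CC(=O)C[C@](C)(CCC2(C(C)C)OCCO2)CC1
F4 | step 9 | (S)-3,6-dimethyl-6-(4-methyl-3-oxopentyl)cyclohept-2-en-1-one | CC1=CC(=O)C[C@](C)(CCC(=O)C(C)C)CC1
F5 | step 10 | (3R,3aS,8aS)-3-hydroxy-6,8a-dimethyl-3-(propan-2-yl)-2,3,3a,7,8,8a-hexahydroazulen-4(1H)-one | O=C1C=C(C)CC[C@@]2(C)CC[C@@](O)(C(C)C)[C@@H]12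
F6 | step 10 | (S)-3,6-dimethyl-6-(4-methyl-3-oxopentyl)cyclohept-2-en-1-one | CC1=CC(=O)C[C@](C)(CCC(=O)C(C)C)CC1
F7 | step 5 | 3,6-dimethylcyclohepta-2,6-dien-1-ol | CC1=CC(O)C=C(C)CC1
F8 | step 5 | (1R,2S,7S)-4,7-dimethylbicyclo[5.1.0]oct-3-en-2-ol | O[C@H]1C=C(C)CC[C@@]2(C)C[C@@H]12
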